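Time is the thing to watch when you repeat these runs, at the one temperature they share: how long a flask needs to turn its charge through, and how long target then has to sit.

| flask | starting material | catalyst | time |
|---|---|---|---|
| grey | 0.400 M | 0.00800 M |  |
| violet | 0.200 M | 0.00800 M |  |
| green | 0.400 M | 0.0160 M |  |
| ochre | 0.400 M | 0.0520 M | 82 min |

| grey run: time / min | grey run: [target] / M | violet run: time / min | violet run: [target] / M | green run: time / min | green run: [target] / M |
|---|---|---|---|---|---|
| 6.2 | 0.032 | 6.2 | 0.016 | 6.2 | 0.067 |
| 19 | 0.083 | 19 | 0.053 | 19 | 0.143 |
| 36 | 0.124 | 36 | 0.092 | 36 | 0.224 |
| 57 | 0.163 | 57 | 0.094 | 57 | 0.257 |
| 82 | 0.183 | 82 | 0.097 | 82 | 0.223 |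

(scatter of a reading: 0.006 M)

- how the opening rate goes with [starting material] round the charge of the grey run: the exponent of the rate at two percent of starting material gone to target (one fixed amount of target, the same in the runs compared)
- how the opening rate goes with [catalyst] round the charge of the grey run: the exponent of the rate at two percent of starting material gone to target
- target in the ochre run at 82 min, as a share of the starting material charged

- Overall: starting material -> target, with catalyst as catalyst.
- Constant volume, constant temperature.
- A reading of a species includes what of it is bound.
- An order is taken over about fifteen percent of the charge, up and down.

Start by counting turnovers. By 19 min the grey run reads c(target) = 0.083 M on 0.00800 M of catalyst, so over those minutes each catalyst in the grey run has turned over at an average pace of 0.546 min⁻¹, a reading of the turnover frequency. A flask owes as many turnovers as its charge of starting material divided by its catalyst, and those turnovers divided by the pace give its turnover time: the time to turn the charge through if the pace held. It is a rough clock: the pace need not hold as starting material goes.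

The green run has the starting material of the grey run and owes 25.0 turnovers, which at the grey pace takes 45.8 min. The ochre run has that charge too and owes 7.69, which at the grey pace takes 14.1 min. At a steady pace the average target is made midway through the turnover time, so it has aged by the clock time less that midpoint.

In the green run the readings fall from 0.257 M at 57 min to 0.223 M at 82 min, after its turnover time has passed. Take the green charge as made and the shortfall as a first-order loss of target over that average age, and the loss constant is 0.009885 min⁻¹. Applied to the average age in the ochre run, my reckoning leaves 47.7% of the charge as target at 82 min.

The forecast gave orders of 1 in starting material and 1 in catalyst, and 58% for the ochre run, which stands above my figure. Its ground was that “The late behaviour looks like a reversible stop”.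

The flask gives orders of 0.59 and 1.0, and 47.0% of the charge as target in the ochre run.

    catalyst + starting material → target + catalyst (6.780 M⁻¹ min⁻¹)
    2 starting material ⇌ idle substrate dimer, settled at all times (18.80 M⁻¹)
    target → decomposed product (0.01038 min⁻¹)

The ochre run falls short of its charge through the conversion of target into decomposed product: with that step taken away, the same run gives 100% in place of 47.0%. Its turnover time of 14.1 min gives target a reckoned average age of 75.0 min at 82 min, so 47.0% reads as a loss constant of 0.01009 min⁻¹. Carried to the green run with its turnover time of 45.8 min, that constant gives c(target) = 0.220 M at 82 min, and the reading there is 0.223 M.

All runs were computed with made-up constants, noise included.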